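## The problem

Compound 26 is a 5,7,4'-trihydroxyflavone in which C3 of ring C and the 2'-oxygen of ring B are joined by a two-carbon bridge, so that a seven-membered dihydrooxepine (C3, C2, C1', C2', O, C12, C11) is fused to the pyranone and to ring B, and ring A carries prenyl groups at C6 and C8 (flavone numbering; C11 is the methylene on C3, C12 the oxygen-bearing stereocentre, C13 the carbinol carbon of the 2-hydroxypropan-2-yl group). C12 is the only stereocentre (R; O > C13 > C11 > H), so nothing in the molecule can control it: it must be bought or made enantioselectively and then kept away from conditions that make C12–H acidic. The C12–O bond is flanked by the fully substituted C13, so an SN2 etherification at C12 is only attractive before C13 carries its two methyl groups. The same ether sits β to C11, so a carbanion at C11 would expel the ring B phenoxide; C11 has to react as an electrophile or as a radical. The prenyl groups ortho to free phenols cyclise to chromans in strong acid and do not survive halonium reagents or hydrogenation, the tertiary alcohol can dehydrate, and the pyranone is opened by hard nucleophiles at C2. In ring A, C6 and C8 are the only unsubstituted positions and both are activated by the phenols, which allows late halogenation and cross-coupling. The feature that opens the plan is that C3 is an sp2 carbon which leaves an ynone iodocyclisation already bearing iodine, while C11 can be carried as an aldehyde directly beside C12 on the 2'-oxygen, so a neutral alkenyl iodide–aldehyde coupling can form C3–C11 and close the oxepine in one operation.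

## Retrosynthesis

**Protecting groups last.** Target 26 is traced to 25, its tris-MOM ether with C13–O silylated. No skeletal bond is made in the last step, and one mild acid treatment frees all four hydroxyls. No hydrogenation or Lewis acid is needed once the prenyl groups are present.

**C6–prenyl and C8–prenyl.** Both aryl–allyl bonds of 25 are cut to the diiodide 24 and a prenylstannane. Direct C-prenylation of a phloroglucinol-type ring gives O/C and mono/di mixtures. Carrying the prenyl groups from the start would expose them to ICl (step 11) and H2 (step 17). Diiodide 24 comes from 22 through 23; 22 has free phenols only in ring A, so iodination is directed to C6 and C8. The forward reaction must transfer the prenyl group through its α-carbon at two crowded positions.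

**C11–O and the benzyl ethers.** Diol 22 goes back to the bis-benzyl ether 21, and the C11 methylene of 21 to the carbinol 19 through thionocarbonate 20. A radical deoxygenation is chosen because a C11 radical neither eliminates the β-aryloxy group as an anion would nor invites hydride shift from C12 as a cation might.

**C3–C11 (key cut).** Carbinol 19 is opened to the iodoflavone aldehyde 18. The neighbouring cuts are less attractive:
- cutting C12–O would require etherification at a neopentyl-like secondary carbon inside a seven-membered ring;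
- cutting C2–C1' would require a coupling across a tetrasubstituted alkene;
- C11–C12 has no polar handle.

Compound 18 has one ring fewer and its stereocentre is already in place. The forward reaction must prefer the aldehyde to the C4 carbonyl and must not be basic.

**Oxidation level of C11.** Aldehyde 18 comes from alcohol 17 and this from PMB ether 16. The aldehyde is released only just before use. PMB is chosen because DDQ removes it beside silyl, MOM and benzyl ethers and the C–I bond.

**O1–C2 and C3–I.** Iodoflavone 16 is cut to ynone 15. Iodocyclisation closes ring C and places iodine at C3 in the same step; iodinating a preformed 5,7-dialkoxyflavone would favour C6/C8 instead.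

**C4–alkyne.** Ynone 15 comes from propargylic alcohol 14, formed from acetylide 13 (from dibromoalkene 10) and aldehyde 12; 12 is the tribenzyl ether of 11. This joins rings A and B convergently.

**C13–methyl bonds and the alkyne carbon.** Silyl ether 10 goes back through tertiary alcohol 9 and ester 8 to aldehyde ester 7. The two methyl groups arrive by Grignard addition to an ester, and the alkyne carbon by Corey–Fuchs homologation of the ring B aldehyde.

**C12–O.** Ether 7 is cut to phenol 6 and hydroxy ester 4. At this stage C12 is α to an ester and carries only CH2OPMB, so Mitsunobu displacement is activated, unhindered and inverts cleanly. The alternative of etherifying a 2,3-dihydroxy-3-methylbutanoate would be neopentyl-like and complicated by the free 1,2-diol. Ester 4 comes from methyl glycerate 2 through the stannylene acetal 3, 2 from the commercial acetonide 1, and 6 from 5.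

## Roads not taken

**Alternative 1:** Ring C is cut at C4–C4a and O1–C2. Heating phloroglucinol A1 with the benzoxepinone β-keto ester A2 would C-acylate the triphenol and cyclodehydrate onto the ketone to give the 5,7-dihydroxy oxepinoflavone A3.
- Merits: very convergent, no ring A protecting groups, no chromium, and no C11 oxygen to remove. In step count it is clearly better than the chosen plan up to the stage of 22.
- Weak points: this thermal condensation normally needs a solvent-free melt well above 200 °C, which threatens the tertiary alcohol (dehydration) and the aryl silyl ether. The ketone of A2 is a hindered ortho-alkoxyaryl ketone in a seven-membered ring with a tertiary α-carbon, so cyclodehydration in the chromone sense is not assured against coumarin-type closure. A3 still needs the late iodination and prenylation.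
- Comparison: the chosen plan pays with the deoxygenation and benzyl handling. It offers a ring closure at room temperature under neutral conditions and a C12 that never sees heat or acid before the last step.

**Alternative 2:** The cut is at C2–C3, with the 1,3-dioxygenation masked. The ring B aldoxime A4 would be oxidised to the nitrile oxide A5, which adds across the tethered ring A alkyne to give the isoxazole-fused dihydrobenzoxepine A6.
- Merits: oxepine and masked ring C form together, regiochemistry is fixed by the tether, and the prenyl groups are present from the start, so the four late ring A steps and all tin and chromium reagents are avoided.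
- Weak points: the oxidants that convert an aldoxime into a nitrile oxide (hypochlorite, N-chloro reagents, PhI(OAc)2) also attack prenyl alkenes and the tris-MOM-oxy ring. The alkyne of A4 is flanked by two ortho substituents, so nitrile oxide dimerisation may outrun a slow cycloaddition. After A6 the N–O bond must be cleaved without hydrogenating the prenyl groups (for example with Mo(CO)6), the nitrogen hydrolysed and ring C closed by acid in the presence of prenylated phenols. Building the diprenylated aryl alkyne half of A4 is itself long.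
- Comparison: fewer late steps, but about three unmasking steps are added and the most sensitive groups are present throughout. The chosen plan keeps the prenyl groups out until the penultimate step.

**Alternative 3:** Ring C is cut at C3–C4 and O1–C2. Under [Cp*RhCl2]2 and Cu(OAc)2, the formyl C–H and phenol O–H of salicylaldehyde A7 would add across the aryl alkyl alkyne A8 to give chromone A9, with the side chain already on C3 as its acetonide.
- Merits: highly convergent; C3–C11 comes in with the alkyne, so there is no C11 oxygen to remove and no redox adjustment at C11. In step economy this road is better.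
- Weak points: the usual preference for aryl next to oxygen may erode for an ortho-bromoaryl alkyne, and the reaction runs hot with stoichiometric copper. The oxepine must then be closed by intramolecular aryl–oxygen coupling of the bromide with a secondary alcohol flanked by a tertiary carbinol. Hindered secondary alcohols in such couplings suffer β-hydride elimination and hydrodebromination, and the diol must first be differentiated.
- Comparison: the chosen plan makes the hardest bond, C12–O, first, by SN2 on a small molecule, and closes the ring through carbon–carbon bond formation between an alkenyl iodide and an aldehyde.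

Key step: step 14

Remark on the chemistry: C12 keeps one spatial arrangement from step 4 to the target; its descriptor reads R throughout except in aldehyde 18 (and F1–F3), where the higher rank of the C11 carbonyl carbon turns it into S.

## Route

Step 1
Reactants: 1 methyl (4S)-2,2-dimethyl-1,3-dioxolane-4-carboxylate
Product: 2 methyl (2S)-2,3-dihydroxypropanoate
Conditions: p-TsOH·H2O (cat.), MeOH, rt
Reagents that add atoms: none
Why: Acid-catalysed transketalisation in methanol releases the 1,2-diol; the stereocentre is not involved and the methyl ester is kept because methanol is the solvent.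

Step 2
Reactants: 2 methyl (2S)-2,3-dihydroxypropanoate
Product: 4 methyl (2S)-2-hydroxy-3-[(4-methoxybenzyl)oxy]propanoate, via dibutylstannylene acetal 3 (not isolated)
Conditions: Bu2SnO, toluene, reflux (Dean–Stark); then PMBCl, Bu4NI (cat.), 80 °C
Reagents that add atoms: 4-methoxybenzyl chloride, COc1ccc(CCl)cc1
Why: Stannylene-acetal monoalkylation: the acetal of a terminal 1,2-diol is alkylated at the primary oxygen, which is less hindered and not deactivated by the ester; no base touches the α-hydroxy ester centre.

Step 3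
Reactants: 5 2,4-dihydroxybenzaldehyde
Product: 6 2-hydroxy-4-(methoxymethoxy)benzaldehyde
Conditions: MOMCl (1.05 equiv), i-Pr2NEt, CH2Cl2, 0 °C → rt
Reagents that add atoms: chloromethyl methyl ether, COCCl
Why: Chemoselective Williamson-type O-alkylation: the 2-hydroxyl is hydrogen-bonded to the formyl group and far less nucleophilic than the 4-hydroxyl, so one equivalent of MOMCl should protect the 4-position only.

Step 4
Reactants: 6 2-hydroxy-4-(methoxymethoxy)benzaldehyde; 4 methyl (2S)-2-hydroxy-3-[(4-methoxybenzyl)oxy]propanoate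
Product: 7 methyl (2R)-2-[2-formyl-5-(methoxymethoxy)phenoxy]-3-[(4-methoxybenzyl)oxy]propanoate
Conditions: PPh3, DIAD, THF, 0 °C → rt
Reagents that add atoms: none
Why: Mitsunobu etherification of an acidic ortho-formylphenol with an α-hydroxy ester is an SN2 displacement of the oxyphosphonium group with clean inversion, turning (2S)-4 into the (2R)-aryl ether; C12 is here activated by the ester and unhindered.

Step 5
Reactants: 7 methyl (2R)-2-[2-formyl-5-(methoxymethoxy)phenoxy]-3-[(4-methoxybenzyl)oxy]propanoate
Product: 8 methyl (2R)-2-[2-(2,2-dibromoethenyl)-5-(methoxymethoxy)phenoxy]-3-[(4-methoxybenzyl)oxy]propanoate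
Conditions: CBr4, PPh3, Et3N, CH2Cl2, 0 °C
Reagents that add atoms: carbon tetrabromide, BrC(Br)(Br)Br
Why: Corey–Fuchs dibromoolefination (Wittig reaction of Ph3P=CBr2) is selective for the aldehyde over the ester; Et3N buffers the acidic phosphorus by-products so the MOM and PMB ethers survive, and removing the formyl group ends any chance of aldol closure onto the α-aryloxy ester.

Step 6
Reactants: 8 methyl (2R)-2-[2-(2,2-dibromoethenyl)-5-(methoxymethoxy)phenoxy]-3-[(4-methoxybenzyl)oxy]propanoate
Product: 9 (3R)-3-[2-(2,2-dibromoethenyl)-5-(methoxymethoxy)phenoxy]-4-[(4-methoxybenzyl)oxy]-2-methylbutan-2-ol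
Conditions: MeMgBr (3.5 equiv), THF, −78 → 0 °C
Reagents that add atoms: methylmagnesium bromide, C[Mg]Br
Why: Double Grignard addition to the ester builds C13 with both methyl groups; the dibromoalkene does not exchange with MeMgBr at this temperature, and enolisation of the transient methyl ketone can only divert material, since the alkoxide product has no acidic hydrogen at C12.

Step 7
Reactants: 9 (3R)-3-[2-(2,2-dibromoethenyl)-5-(methoxymethoxy)phenoxy]-4-[(4-methoxybenzyl)oxy]-2-methylbutan-2-ol
Product: 10 {[(3R)-3-[2-(2,2-dibromoethenyl)-5-(methoxymethoxy)phenoxy]-4-[(4-methoxybenzyl)oxy]-2-methylbutan-2-yl]oxy}triethylsilane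
Conditions: TESOTf, 2,6-lutidine, CH2Cl2, −78 °C
Reagents that add atoms: triethylsilyl trifluoromethanesulfonate, CC[Si](CC)(CC)OS(=O)(=O)C(F)(F)F
Why: Silylation of a tertiary alcohol needs the silyl triflate; at −78 °C with 2,6-lutidine it is fast, while the aryl MOM and PMB ethers should not be attacked.

Step 8
Reactants: 11 2,4,6-trihydroxybenzaldehyde
Product: 12 2,4,6-tris(benzyloxy)benzaldehyde
Conditions: BnBr, K2CO3, DMF, 60 °C
Reagents that add atoms: benzyl bromide, BrCc1ccccc1
Why: Exhaustive Williamson benzylation; the formyl group lowers the C-nucleophilicity of the phloroglucinol ring so that O-alkylation should prevail.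

Step 9
Reactants: 10 {[(3R)-3-[2-(2,2-dibromoethenyl)-5-(methoxymethoxy)phenoxy]-4-[(4-methoxybenzyl)oxy]-2-methylbutan-2-yl]oxy}triethylsilane; 12 2,4,6-tris(benzyloxy)benzaldehyde
Product: 14 1-[2,4,6-tris(benzyloxy)phenyl]-3-[2-({(2R)-1-[(4-methoxybenzyl)oxy]-3-methyl-3-[(triethylsilyl)oxy]butan-2-yl}oxy)-4-(methoxymethoxy)phenyl]prop-2-yn-1-ol (both carbinol epimers), via lithium acetylide 13 (not isolated)
Conditions: n-BuLi (2.1 equiv), THF, −78 → 0 °C; then 12, −78 → 0 °C; H2O quench
Reagents that add atoms: none
Why: Second stage of the Corey–Fuchs sequence: bromine–lithium exchange and Fritsch–Buttenberg–Wiechell rearrangement give the alkyne, which the second equivalent of n-BuLi turns into acetylide 13; 1,2-addition to aldehyde 12 gives the propargylic alcohol, whose new carbinol centre is uncontrolled and is destroyed in step 10.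

Step 10
Reactants: 14 1-[2,4,6-tris(benzyloxy)phenyl]-3-[2-({(2R)-1-[(4-methoxybenzyl)oxy]-3-methyl-3-[(triethylsilyl)oxy]butan-2-yl}oxy)-4-(methoxymethoxy)phenyl]prop-2-yn-1-ol
Product: 15 1-[2,4,6-tris(benzyloxy)phenyl]-3-[2-({(2R)-1-[(4-methoxybenzyl)oxy]-3-methyl-3-[(triethylsilyl)oxy]butan-2-yl}oxy)-4-(methoxymethoxy)phenyl]prop-2-yn-1-one
Conditions: MnO2, CH2Cl2, rt
Reagents that add atoms: none
Why: MnO2 oxidation of a doubly activated (benzylic and propargylic) alcohol under neutral conditions, so the electron-rich, easily ionised carbinol never meets acid.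

Step 11
Reactants: 15 1-[2,4,6-tris(benzyloxy)phenyl]-3-[2-({(2R)-1-[(4-methoxybenzyl)oxy]-3-methyl-3-[(triethylsilyl)oxy]butan-2-yl}oxy)-4-(methoxymethoxy)phenyl]prop-2-yn-1-one
Product: 16 5,7-bis(benzyloxy)-3-iodo-2-[2-({(2R)-1-[(4-methoxybenzyl)oxy]-3-methyl-3-[(triethylsilyl)oxy]butan-2-yl}oxy)-4-(methoxymethoxy)phenyl]-4H-chromen-4-one
Conditions: ICl (1.2 equiv), CH2Cl2, −78 °C; aq. Na2S2O3
Reagents that add atoms: iodine monochloride, ClI
Why: Electrophilic iodocyclisation of an ortho-alkoxyaryl ynone: iodonium activation, 6-endo-dig attack of a ring A benzyloxy oxygen at the alkyne carbon bearing ring B (the site best able to carry positive charge) and debenzylation of the oxonium ion by chloride give ring C with iodine at C3; the ring B ether oxygen cannot compete productively because its hindered secondary alkyl group cannot be lost.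

Step 12
Reactants: 16 5,7-bis(benzyloxy)-3-iodo-2-[2-({(2R)-1-[(4-methoxybenzyl)oxy]-3-methyl-3-[(triethylsilyl)oxy]butan-2-yl}oxy)-4-(methoxymethoxy)phenyl]-4H-chromen-4-one
Product: 17 5,7-bis(benzyloxy)-2-[2-({(2R)-1-hydroxy-3-methyl-3-[(triethylsilyl)oxy]butan-2-yl}oxy)-4-(methoxymethoxy)phenyl]-3-iodo-4H-chromen-4-one
Conditions: DDQ, CH2Cl2/pH 7 buffer, 0 °C → rt
Reagents that add atoms: none
Why: Oxidative PMB cleavage by DDQ (hydride abstraction, then hydrolysis of the oxocarbenium ion); benzyl, MOM and silyl ethers and the C–I bond are inert under buffered conditions.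

Step 13
Reactants: 17 5,7-bis(benzyloxy)-2-[2-({(2R)-1-hydroxy-3-methyl-3-[(triethylsilyl)oxy]butan-2-yl}oxy)-4-(methoxymethoxy)phenyl]-3-iodo-4H-chromen-4-one
Product: 18 (2S)-2-{2-[5,7-bis(benzyloxy)-3-iodo-4-oxo-4H-chromen-2-yl]-5-(methoxymethoxy)phenoxy}-3-methyl-3-[(triethylsilyl)oxy]butanal
Conditions: Dess–Martin periodinane, NaHCO3, CH2Cl2, 0 °C → rt; used crude
Reagents that add atoms: none
Why: Dess–Martin oxidation under buffered, non-basic conditions should give the α-aryloxy aldehyde without enolisation; the crude aldehyde is taken on at once.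

Step 14
Reactants: 18 (2S)-2-{2-[5,7-bis(benzyloxy)-3-iodo-4-oxo-4H-chromen-2-yl]-5-(methoxymethoxy)phenoxy}-3-methyl-3-[(triethylsilyl)oxy]butanal
Product: 19 (12R)-5,7-bis(benzyloxy)-11-hydroxy-4'-(methoxymethoxy)-12-{2-[(triethylsilyl)oxy]propan-2-yl}oxepinoflavone (bridge C3–C11H(OH)–C12H–O–C2'; both C11 epimers)
Conditions: CrCl2 (8 equiv), NiCl2 (2 mol %), degassed DMF, rt, high dilution (slow addition of 18)
Reagents that add atoms: none
Why: Divalent chromium reduces NiCl2 to zerovalent nickel, which inserts into the C3–I bond; transmetalation gives a C3-bound alkenyl species of trivalent chromium that adds to the tethered aldehyde carbon C11, forming C3–C11 and, after aqueous work-up, the C11 carbinol. The closest known reaction type is the intramolecular Nozaki–Hiyama–Kishi coupling of alkenyl iodides with aldehydes, widely used for medium and large rings. The oxepine closes in a 7-exo-trig mode (C3, C2, C1', C2', O, C12, C11), helped by the fixed cis placement of C3 and the 2'-oxygen across the C2–C1' bond. The new centre C11 forms without control as either epimer, which is acceptable because its oxygen is removed in steps 15 and 16. C12 is not touched because the medium is neutral and non-basic, so the α-aryloxy aldehyde neither enolises nor loses the β-silyloxy group. Selectivity for the aldehyde over the C4 carbonyl and the ether groups follows from the low basicity and strong aldehyde preference of organochromium reagents, and the C3–I bond is the only carbon–halogen bond present. High dilution favours ring closure over intermolecular coupling, and the in-plane sp2 C–Cr bond cannot relax to an oxygen-bound enolate.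

Step 15
Reactants: 19 (12R)-5,7-bis(benzyloxy)-11-hydroxy-4'-(methoxymethoxy)-12-{2-[(triethylsilyl)oxy]propan-2-yl}oxepinoflavone
Product: 20 O-phenyl thionocarbonate of 19 at the C11 oxygen (both C11 epimers)
Conditions: PhOC(S)Cl, pyridine, DMAP (cat.), CH2Cl2, rt
Reagents that add atoms: O-phenyl chlorothionoformate, S=C(Cl)Oc1ccccc1
Why: Thioacylation of the secondary alcohol (first half of the Barton–McCombie deoxygenation); the reagent acylates hindered alcohols under DMAP catalysis without forming an alkoxide, so no silyl migration from the C13 oxygen can occur.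

Step 16
Reactants: 20 O-phenyl thionocarbonate of 19
Product: 21 (12R)-5,7-bis(benzyloxy)-4'-(methoxymethoxy)-12-{2-[(triethylsilyl)oxy]propan-2-yl}oxepinoflavone (bridge C3–C11H2–C12H–O–C2')
Conditions: Bu3SnH, AIBN, toluene, 90 °C
Reagents that add atoms: none
Why: Barton–McCombie radical deoxygenation: the stannyl radical adds to C=S, fragmentation gives a C11 radical stabilised by conjugation with C3=C2, and hydrogen transfer from Bu3SnH gives the methylene; both C11 epimers converge and C12 is not involved.

Step 17
Reactants: 21 (12R)-5,7-bis(benzyloxy)-4'-(methoxymethoxy)-12-{2-[(triethylsilyl)oxy]propan-2-yl}oxepinoflavone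
Product: 22 (12R)-5,7-dihydroxy-4'-(methoxymethoxy)-12-{2-[(triethylsilyl)oxy]propan-2-yl}oxepinoflavone
Conditions: H2 (1 atm), Pd/C, EtOAc/THF, rt
Reagents that add atoms: none
Why: Hydrogenolysis of the two aryl benzyl ethers over Pd/C; the tetrasubstituted C2=C3 bond, the MOM ether and the tertiary silyl ether are expected to survive in a non-alcoholic solvent.

Step 18
Reactants: 22 (12R)-5,7-dihydroxy-4'-(methoxymethoxy)-12-{2-[(triethylsilyl)oxy]propan-2-yl}oxepinoflavone
Product: 23 (12R)-5,7-dihydroxy-6,8-diiodo-4'-(methoxymethoxy)-12-{2-[(triethylsilyl)oxy]propan-2-yl}oxepinoflavone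
Conditions: NIS (2.1 equiv), DMF, 0 °C → rt, dark
Reagents that add atoms: N-iodosuccinimide, O=C1CCC(=O)N1I
Why: Electrophilic aromatic iodination: C6 and C8 are the only free positions of ring A and lie ortho/para to free phenols, whereas ring B carries only ethers and is deactivated by the pyranone, so two equivalents of NIS should iodinate ring A selectively.

Step 19
Reactants: 23 (12R)-5,7-dihydroxy-6,8-diiodo-4'-(methoxymethoxy)-12-{2-[(triethylsilyl)oxy]propan-2-yl}oxepinoflavone
Product: 24 (12R)-6,8-diiodo-5,7,4'-tris(methoxymethoxy)-12-{2-[(triethylsilyl)oxy]propan-2-yl}oxepinoflavone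
Conditions: NaH, MOMCl, DMF, 0 °C → rt
Reagents that add atoms: chloromethyl methyl ether, COCCl
Why: Williamson-type acetal protection of both phenols (the chelated 5-hydroxyl needs the phenoxide, hence NaH); masking them suppresses protodeiodination and phenoxide interference in the coupling and adds no later step, since all MOM groups leave together.

Step 20
Reactants: 24 (12R)-6,8-diiodo-5,7,4'-tris(methoxymethoxy)-12-{2-[(triethylsilyl)oxy]propan-2-yl}oxepinoflavone
Product: 25 (12R)-5,7,4'-tris(methoxymethoxy)-6,8-bis(3-methylbut-2-enyl)-12-{2-[(triethylsilyl)oxy]propan-2-yl}oxepinoflavone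
Conditions: tributyl(3-methylbut-2-enyl)stannane (3 equiv), Pd(PPh3)4 (10 mol %), CuI (20 mol %), DMF, 90 °C
Reagents that add atoms: tributyl(3-methylbut-2-enyl)stannane, CC(C)=CC[Sn](CCCC)(CCCC)CCCC
Why: Twofold Stille coupling: oxidative addition of zerovalent palladium into each C–I bond, transmetalation of the allylic stannane and reductive elimination from the less substituted terminus of the prenyl ligand should give linear prenyl groups at C6 and C8.

Step 21
Reactants: 25 (12R)-5,7,4'-tris(methoxymethoxy)-6,8-bis(3-methylbut-2-enyl)-12-{2-[(triethylsilyl)oxy]propan-2-yl}oxepinoflavone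
Product: 26 CNP0328977.2, (12R)-5,7,4'-trihydroxy-12-(2-hydroxypropan-2-yl)-6,8-bis(3-methylbut-2-enyl)oxepinoflavone
Conditions: HCl (3 M aq.), MeOH/THF, 40 °C
Reagents that add atoms: none
Why: Acid-catalysed cleavage of the three MOM acetals and the tertiary silyl ether in one operation; dilute acid at mild temperature is used so that the ortho-prenylphenols do not cyclise to chromans and the tertiary alcohol does not dehydrate.

## Compound list

1 | methyl (4S)-2,2-dimethyl-1,3-dioxolane-4-carboxylate | COC(=O)[C@@H]1COC(C)(C)O1 | starting material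
2 | methyl (2S)-2,3-dihydroxypropanoate | COC(=O)[C@@H](O)CO | intermediate
3 | methyl (4S)-2,2-dibutyl-1,3,2-dioxastannolane-4-carboxylate (stannylene acetal of 2) | COC(=O)[C@@H]1CO[Sn](CCCC)(CCCC)O1 | intermediate (not isolated)
4 | methyl (2S)-2-hydroxy-3-[(4-methoxybenzyl)oxy]propanoate | COC(=O)[C@@H](O)COCc1ccc(OC)cc1 | intermediate
5 | 2,4-dihydroxybenzaldehyde | O=Cc1ccc(O)cc1O | starting material
6 | 2-hydroxy-4-(methoxymethoxy)benzaldehyde | COCOc1ccc(C=O)c(O)c1 | intermediate
7 | methyl (2R)-2-[2-formyl-5-(methoxymethoxy)phenoxy]-3-[(4-methoxybenzyl)oxy]propanoate | COc1ccc(COC[C@H](C(=O)OC)Oc2cc(OCOC)ccc2C=O)cc1 | intermediate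
8 | methyl (2R)-2-[2-(2,2-dibromoethenyl)-5-(methoxymethoxy)phenoxy]-3-[(4-methoxybenzyl)oxy]propanoate | COc1ccc(COC[C@H](C(=O)OC)Oc2cc(OCOC)ccc2C=C(Br)Br)cc1 | intermediate
9 | (3R)-3-[2-(2,2-dibromoethenyl)-5-(methoxymethoxy)phenoxy]-4-[(4-methoxybenzyl)oxy]-2-methylbutan-2-ol | COc1ccc(COC[C@H](C(C)(C)O)Oc2cc(OCOC)ccc2C=C(Br)Br)cc1 | intermediate
10 | {[(3R)-3-[2-(2,2-dibromoethenyl)-5-(methoxymethoxy)phenoxy]-4-[(4-methoxybenzyl)oxy]-2-methylbutan-2-yl]oxy}triethylsilane | COc1ccc(COC[C@H](C(C)(C)O[Si](CC)(CC)CC)Oc2cc(OCOC)ccc2C=C(Br)Br)cc1 | intermediate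
11 | 2,4,6-trihydroxybenzaldehyde | O=Cc1c(O)cc(O)cc1O | starting material
12 | 2,4,6-tris(benzyloxy)benzaldehyde | O=Cc1c(OCc2ccccc2)cc(OCc2ccccc2)cc1OCc1ccccc1 | intermediate
13 | lithium acetylide of 2-({(2R)-1-[(4-methoxybenzyl)oxy]-3-methyl-3-[(triethylsilyl)oxy]butan-2-yl}oxy)-4-(methoxymethoxy)phenylacetylene | COc1ccc(COC[C@H](C(C)(C)O[Si](CC)(CC)CC)Oc2cc(OCOC)ccc2C#C[Li])cc1 | intermediate (not isolated)
14 | 1-[2,4,6-tris(benzyloxy)phenyl]-3-[2-({(2R)-1-[(4-methoxybenzyl)oxy]-3-methyl-3-[(triethylsilyl)oxy]butan-2-yl}oxy)-4-(methoxymethoxy)phenyl]prop-2-yn-1-ol (both carbinol epimers) | COc1ccc(COC[C@H](C(C)(C)O[Si](CC)(CC)CC)Oc2cc(OCOC)ccc2C#CC(O)c2c(OCc3ccccc3)cc(OCc3ccccc3)cc2OCc2ccccc2)cc1 | intermediate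
15 | 1-[2,4,6-tris(benzyloxy)phenyl]-3-[2-({(2R)-1-[(4-methoxybenzyl)oxy]-3-methyl-3-[(triethylsilyl)oxy]butan-2-yl}oxy)-4-(methoxymethoxy)phenyl]prop-2-yn-1-one | COc1ccc(COC[C@H](C(C)(C)O[Si](CC)(CC)CC)Oc2cc(OCOC)ccc2C#CC(=O)c2c(OCc3ccccc3)cc(OCc3ccccc3)cc2OCc2ccccc2)cc1 | intermediate
16 | 5,7-bis(benzyloxy)-3-iodo-2-[2-({(2R)-1-[(4-methoxybenzyl)oxy]-3-methyl-3-[(triethylsilyl)oxy]butan-2-yl}oxy)-4-(methoxymethoxy)phenyl]-4H-chromen-4-one | COc1ccc(COC[C@H](C(C)(C)O[Si](CC)(CC)CC)Oc2cc(OCOC)ccc2-c2oc3cc(OCc4ccccc4)cc(OCc4ccccc4)c3c(=O)c2I)cc1 | intermediate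
17 | 5,7-bis(benzyloxy)-2-[2-({(2R)-1-hydroxy-3-methyl-3-[(triethylsilyl)oxy]butan-2-yl}oxy)-4-(methoxymethoxy)phenyl]-3-iodo-4H-chromen-4-one | OC[C@H](C(C)(C)O[Si](CC)(CC)CC)Oc1cc(OCOC)ccc1-c1oc2cc(OCc3ccccc3)cc(OCc3ccccc3)c2c(=O)c1I | intermediate
18 | (2S)-2-{2-[5,7-bis(benzyloxy)-3-iodo-4-oxo-4H-chromen-2-yl]-5-(methoxymethoxy)phenoxy}-3-methyl-3-[(triethylsilyl)oxy]butanal | O=C[C@H](C(C)(C)O[Si](CC)(CC)CC)Oc1cc(OCOC)ccc1-c1oc2cc(OCc3ccccc3)cc(OCc3ccccc3)c2c(=O)c1I | intermediate
19 | (12R)-5,7-bis(benzyloxy)-11-hydroxy-4'-(methoxymethoxy)-12-{2-[(triethylsilyl)oxy]propan-2-yl}oxepinoflavone (both C11 epimers) | c1ccccc1COc1cc(OCc2ccccc2)c2c(c1)oc1c(c2=O)C(O)[C@H](C(C)(C)O[Si](CC)(CC)CC)Oc2cc(OCOC)ccc2-1 | intermediate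
20 | C11 O-phenyl thionocarbonate of 19 (both C11 epimers) | c1ccccc1COc1cc(OCc2ccccc2)c2c(c1)oc1c(c2=O)C(OC(=S)Oc2ccccc2)[C@H](C(C)(C)O[Si](CC)(CC)CC)Oc2cc(OCOC)ccc2-1 | intermediate
21 | (12R)-5,7-bis(benzyloxy)-4'-(methoxymethoxy)-12-{2-[(triethylsilyl)oxy]propan-2-yl}oxepinoflavone | c1ccccc1COc1cc(OCc2ccccc2)c2c(c1)oc1c(c2=O)C[C@H](C(C)(C)O[Si](CC)(CC)CC)Oc2cc(OCOC)ccc2-1 | intermediate
22 | (12R)-5,7-dihydroxy-4'-(methoxymethoxy)-12-{2-[(triethylsilyl)oxy]propan-2-yl}oxepinoflavone | Oc1cc(O)c2c(c1)oc1c(c2=O)C[C@H](C(C)(C)O[Si](CC)(CC)CC)Oc2cc(OCOC)ccc2-1 | intermediate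
23 | (12R)-5,7-dihydroxy-6,8-diiodo-4'-(methoxymethoxy)-12-{2-[(triethylsilyl)oxy]propan-2-yl}oxepinoflavone | Oc1c(I)c(O)c2c(c1I)oc1c(c2=O)C[C@H](C(C)(C)O[Si](CC)(CC)CC)Oc2cc(OCOC)ccc2-1 | intermediate
24 | (12R)-6,8-diiodo-5,7,4'-tris(methoxymethoxy)-12-{2-[(triethylsilyl)oxy]propan-2-yl}oxepinoflavone | COCOc1c(I)c(OCOC)c2c(c1I)oc1c(c2=O)C[C@H](C(C)(C)O[Si](CC)(CC)CC)Oc2cc(OCOC)ccc2-1 | intermediate
25 | (12R)-5,7,4'-tris(methoxymethoxy)-6,8-bis(3-methylbut-2-enyl)-12-{2-[(triethylsilyl)oxy]propan-2-yl}oxepinoflavone | COCOc1c(CC=C(C)C)c(OCOC)c2c(c1CC=C(C)C)oc1c(c2=O)C[C@H](C(C)(C)O[Si](CC)(CC)CC)Oc2cc(OCOC)ccc2-1 | intermediate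
26 | CNP0328977.2, (12R)-5,7,4'-trihydroxy-12-(2-hydroxypropan-2-yl)-6,8-bis(3-methylbut-2-enyl)oxepinoflavone | CC(C)=CCc1c(O)c(CC=C(C)C)c2oc3c(c(=O)c2c1O)C[C@H](C(C)(C)O)Oc1cc(O)ccc1-3 | target

## Step count and least certain steps

Total: 21 steps. Longest linear sequence: 19 steps (from 1 through steps 1, 2, 4–7 and 9–21).

**Step 14 (key step).** The most likely failure is reduction of the C3–I bond without ring closure (protodemetalation of the alkenylchromium species). Addition to an α-branched aldehyde flanked by the quaternary C13, through a seven-membered transition state that twists the C2–C1' bond, may be slow. Enolisation of the aldehyde while it waits is a second loss channel. The fallback sets out from 17 and returns at 19; it replaces the aldehyde by an amide and chromium by magnesium.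
- Oxidation of 17 with TEMPO and PhI(OAc)2 in aqueous MeCN would give (2S)-2-{2-[5,7-bis(benzyloxy)-3-iodo-4-oxo-4H-chromen-2-yl]-5-(methoxymethoxy)phenoxy}-3-methyl-3-[(triethylsilyl)oxy]butanoic acid F1.
- Coupling with MeNHOMe·HCl (EDC·HCl, HOBt, i-Pr2NEt) would give the N-methoxy-N-methyl amide F2.
- Iodine–magnesium exchange with i-PrMgCl·LiCl at −78 °C and intramolecular acylation (Parham-type cyclisation) would give the C11 ketone F3.
- Luche reduction (NaBH4, CeCl3·7H2O, MeOH, −40 °C) would return carbinol 19.

**Step 11.** Electrophilic iodination of the electron-rich benzyloxy- and alkoxy-substituted rings may compete with activation of the alkyne, or dealkylation of the oxonium ion may be slow. The fallback sets out from 10 and returns at 16; ring C is closed without an electrophile and iodine is introduced afterwards by deprotonation.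
- 2,4,6-Trihydroxybenzoic acid would be converted with acetone, TFA and TFAA into 5,7-dihydroxy-2,2-dimethyl-4H-1,3-benzodioxin-4-one F4 and benzylated (BnBr, K2CO3) to the bis-benzyl ether F5.
- Acetylide 13, made from 10 as in step 9, would open F5 with loss of acetone to give the 2-hydroxyaryl ynone F6.
- Amine-mediated 6-endo oxa-Michael cyclisation (Et2NH, then warming) would give the 3-unsubstituted flavone F7.
- Lithiation at C3 with LDA at −78 °C and quenching with I2 would give 16.

**Step 16.** The C11 radical may fragment with loss of the ring B aryloxyl radical (opening the oxepine), or the activated thionocarbonate may undergo thiono-to-thiolo rearrangement before reduction; slow thioacylation in step 15 would add to this. The fallback sets out from 19 and returns at 21. Ionic deoxygenation with Et3SiH and BF3·OEt2 in CH2Cl2 at −78 °C would ionise the carbinol to a cation stabilised by O1 through C2=C3 and reduce it with the silane. The low temperature is meant to spare the silyl and MOM ethers, and no new compound lies on this way.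

**Step 20.** The second coupling at doubly ortho-substituted positions may stall and give protodeiodination, and the prenyl group may transfer through its γ-carbon (1,1-dimethylallyl isomers). The fallback sets out from 24 and returns at 25. Stille coupling with allyltributylstannane (Pd(PPh3)4, DMF) would give the 6,8-diallyl compound F8, which has no regiochemical ambiguity. Cross-metathesis with 2-methylbut-2-ene and second-generation Grubbs catalyst would then convert both allyl groups into prenyl groups.

## Further compounds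

F1 | step 14 | (2S)-2-{2-[5,7-bis(benzyloxy)-3-iodo-4-oxo-4H-chromen-2-yl]-5-(methoxymethoxy)phenoxy}-3-methyl-3-[(triethylsilyl)oxy]butanoic acid | OC(=O)[C@H](C(C)(C)O[Si](CC)(CC)CC)Oc1cc(OCOC)ccc1-c1oc2cc(OCc3ccccc3)cc(OCc3ccccc3)c2c(=O)c1I
F2 | step 14 | (2S)-2-{2-[5,7-bis(benzyloxy)-3-iodo-4-oxo-4H-chromen-2-yl]-5-(methoxymethoxy)phenoxy}-N-methoxy-N,3-dimethyl-3-[(triethylsilyl)oxy]butanamide | CON(C)C(=O)[C@H](C(C)(C)O[Si](CC)(CC)CC)Oc1cc(OCOC)ccc1-c1oc2cc(OCc3ccccc3)cc(OCc3ccccc3)c2c(=O)c1I
F3 | step 14 | (12S)-5,7-bis(benzyloxy)-4'-(methoxymethoxy)-11-oxo-12-{2-[(triethylsilyl)oxy]propan-2-yl}oxepinoflavone (C11 ketone) | c1ccccc1COc1cc(OCc2ccccc2)c2c(c1)oc1c(c2=O)C(=O)[C@H](C(C)(C)O[Si](CC)(CC)CC)Oc2cc(OCOC)ccc2-1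
F4 | step 11 | 5,7-dihydroxy-2,2-dimethyl-4H-1,3-benzodioxin-4-one | CC1(C)OC(=O)c2c(O)cc(O)cc2O1
F5 | step 11 | 5,7-bis(benzyloxy)-2,2-dimethyl-4H-1,3-benzodioxin-4-one | CC1(C)OC(=O)c2c(OCc3ccccc3)cc(OCc3ccccc3)cc2O1
F6 | step 11 | 1-[2,4-bis(benzyloxy)-6-hydroxyphenyl]-3-[2-({(2R)-1-[(4-methoxybenzyl)oxy]-3-methyl-3-[(triethylsilyl)oxy]butan-2-yl}oxy)-4-(methoxymethoxy)phenyl]prop-2-yn-1-one | COc1ccc(COC[C@H](C(C)(C)O[Si](CC)(CC)CC)Oc2cc(OCOC)ccc2C#CC(=O)c2c(O)cc(OCc3ccccc3)cc2OCc2ccccc2)cc1
F7 | step 11 | 5,7-bis(benzyloxy)-2-[2-({(2R)-1-[(4-methoxybenzyl)oxy]-3-methyl-3-[(triethylsilyl)oxy]butan-2-yl}oxy)-4-(methoxymethoxy)phenyl]-4H-chromen-4-one | COc1ccc(COC[C@H](C(C)(C)O[Si](CC)(CC)CC)Oc2cc(OCOC)ccc2-c2cc(=O)c3c(OCc4ccccc4)cc(OCc4ccccc4)cc3o2)cc1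
F0 | step 16 | none | none
F8 | step 20 | (12R)-6,8-diallyl-5,7,4'-tris(methoxymethoxy)-12-{2-[(triethylsilyl)oxy]propan-2-yl}oxepinoflavone | COCOc1c(CC=C)c(OCOC)c2c(c1CC=C)oc1c(c2=O)C[C@H](C(C)(C)O[Si](CC)(CC)CC)Oc2cc(OCOC)ccc2-1
A1 | alternative 1 | phloroglucinol | Oc1cc(O)cc(O)c1
A2 | alternative 1 | methyl (2R)-2-(2-hydroxypropan-2-yl)-5-oxo-8-[(triisopropylsilyl)oxy]-2,3,4,5-tetrahydro-1-benzoxepine-4-carboxylate | COC(=O)C1C[C@H](C(C)(C)O)Oc2cc(O[Si](C(C)C)(C(C)C)C(C)C)ccc2C1=O
A3 | alternative 1 | (12R)-5,7-dihydroxy-12-(2-hydroxypropan-2-yl)-4'-[(triisopropylsilyl)oxy]oxepinoflavone | Oc1cc(O)c2c(c1)oc1c(c2=O)C[C@H](C(C)(C)O)Oc2cc(O[Si](C(C)C)(C(C)C)C(C)C)ccc2-1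
A4 | alternative 2 | 2-({(3R)-2-hydroxy-2-methyl-6-[2,4,6-tris(methoxymethoxy)-3,5-bis(3-methylbut-2-enyl)phenyl]hex-5-yn-3-yl}oxy)-4-(methoxymethoxy)benzaldehyde oxime | COCOc1c(CC=C(C)C)c(OCOC)c(CC=C(C)C)c(OCOC)c1C#CC[C@H](C(C)(C)O)Oc1cc(OCOC)ccc1C=NO
A5 | alternative 2 | nitrile oxide derived from A4 | COCOc1c(CC=C(C)C)c(OCOC)c(CC=C(C)C)c(OCOC)c1C#CC[C@H](C(C)(C)O)Oc1cc(OCOC)ccc1C#[N+][O-]
A6 | alternative 2 | isoxazole-fused dihydrobenzoxepine carrying the diprenylated tris(methoxymethoxy) ring A | COCOc1c(CC=C(C)C)c(OCOC)c(CC=C(C)C)c(OCOC)c1-c1onc2c1C[C@H](C(C)(C)O)Oc1cc(OCOC)ccc1-2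
A7 | alternative 3 | 4,6-bis(benzyloxy)-2-hydroxybenzaldehyde | O=Cc1c(O)cc(OCc2ccccc2)cc1OCc1ccccc1
A8 | alternative 3 | (5R)-5-{3-[2-bromo-4-(methoxymethoxy)phenyl]prop-2-ynyl}-2,2,4,4-tetramethyl-1,3-dioxolane | COCOc1ccc(C#CC[C@H]2OC(C)(C)OC2(C)C)c(Br)c1
A9 | alternative 3 | 5,7-bis(benzyloxy)-2-[2-bromo-4-(methoxymethoxy)phenyl]-3-{[(4R)-2,2,5,5-tetramethyl-1,3-dioxolan-4-yl]methyl}-4H-chromen-4-one | O=c1c(C[C@H]2OC(C)(C)OC2(C)C)c(-c2ccc(OCOC)cc2Br)oc2cc(OCc3ccccc3)cc(OCc3ccccc3)c12
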